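Per cent of the first end groups charged is my unit, so a full coupling reads 100 wherever first end groups are the limiting reagent, as in each earlier run.

| flask | first end groups | second end groups | remark | time |
|---|---|---|---|---|
| Friday's | 0.045 M | 0.0794 M | run made earlier |  |
| Sunday's | 0.057 M | 0.0794 M | run made earlier |  |
| Thursday's | 0.081 M | 0.14 M | run made earlier |  |
| theta | 0.050 M | 0.250 M |  | 8.0 min |
| epsilon | 0.081 M | 0.0794 M |  | 2.5 min |

- Friday's (time / s: links / %): 10.0: 94.8; 25.0: 95.8; 50.0: 90.5; 80.0: 86.9
- Sunday's (time / s: links / %): 10.0: 92.5; 15.0: 95.6; 30.0: 93.9; 80.0: 88.2
- Thursday's (time / s: links / %): 20.0: 95.0; 40.0: 90.4; 60.0: 89.2; 80.0: 84.9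

(scatter of a reading: 1 percentage point)

- the analysis behind the earlier runs scatters by 1 percentage point, standard deviation
- on the list of suspects stand: first end groups + second end groups -> links; links <-> isomer of the product; first end groups <-> dormant form

- which one finishes higher in amount of links, in percent of the first end groups charged ("neither" within 2 percentage points) (theta / epsilon / neither)
- amount of links at the end, in percent of the first end groups charged, theta
- amount of links at the end, in percent of the first end groups charged, epsilon

In the earlier runs the readings of links stand highest early, then sink. I take the mean of 3 readings around 40.0 s, which is 91.6%, and the mean of the last readings at 80.0 s, which is 86.7%. I count from a full charge at mixing.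

The first way is plain decay with no way back. Through the last mean it has a half-life of 6.46 min. The second way allows a return. Over the two equal spans, from mixing to the middle mean and from there to the last mean, the second drop is 0.587 of the first, and summing such shrinking drops gives 79.6%, the floor share: the part of the coupled material that stays links once the exchange rests. The approach to it has a half-time of 52.1 s. An even split would put the floor at half, so this reading lies on the side of links.

The ways part at the middle mean. Plain decay gives 93.1% there, against the 91.6% read, and a mean of 3 scatters less than a single reading's 1 percentage point. So plain decay cheats, and its 42.4% for theta falls below the even split. The second way passes through both means by construction, so its floor stays loose.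

Theta's 8.0 min lies far beyond the half-time, so theta reads the floor, 79.6%. In epsilon, second end groups cap coupling at 98.0%. Counting coupling as done at mixing, my share still links after 2.5 min is 82.4%, which gives 80.8% for epsilon. The gap is 1.2 points, within 2 points, so I say neither.

The forecast says epsilon, with 58% for theta and 80% for epsilon, finding “little clear evidence of a plateau by 80 s”.

The flask gives epsilon: 79.0% there, 73.9% in theta.

    first end groups + second end groups → links (k = 7.30 M⁻¹ s⁻¹)
    links ⇌ isomer of the product (K = 0.360, k = 0.00230 s⁻¹)
    first end groups ⇌ dormant form (K = 0.570, k = 0.00150 s⁻¹)

In epsilon, coupling has 91% of its turnover up to the asked time behind it by 0.250 min, and at 2.50 min links are made at 0.102 of the rate at which they are used, each step taken net. The exchange of links and isomer of the product has a relaxation half-life of 1.33 min, reckoned for epsilon, short against theta's 8.0 min. Links in theta end at 73.9% against my 79.6%, so my neither fails.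

In a flask like epsilon with 0.32 M of first end groups, second end groups allow 24.8%, and my share 82.4%, built on the floor share 79.6%, gives 20.4%. The computed flask holds 20.0% links.

All runs come from a simulation for an exercise; scatter was added.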